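## Analysis of the target

The target 14 is a diarylmethane with no stereocentre, so the whole problem is regiochemical. Ring A is a pentasubstituted benzene carrying, in order, CH2OH at C1, H at C2, Br at C3, OH at C4, OH at C5 and, at C6, the CH2 link to ring B, a 3-bromo-4-hydroxyphenyl group. The sensitive groups are the C4/C5 catechol (oxidised by air in base), the C1 hydroxymethyl group para to the C4 hydroxyl (a quinone methide precursor under acid or strong base) and the two aryl bromides, which rule out hydrogenolysis and halogen–metal exchange. The difficulty is to place five different substituents on contiguous carbons of ring A and to tell the two catechol oxygens apart, so that bromine enters C3 only while the activated ring B is present. Substitution of a preformed catechol would have to put the benzyl group into the most crowded position, between an oxygen and a carbon substituent. The strategy rests on one feature: the C4 oxygen is para to the C1 carbon, and the C5 oxygen and the C6 benzyl carbon follow around the ring. C3–C6 are therefore the four sp2 carbons of a 2-silyloxy diene made from the benzylated dione 4, and C1 and C2 are the two alkyne carbons of the propiolate 8.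

## Retrosynthetic reasoning

**14 to 13.** The C1 hydroxymethyl group is traced to a methyl ester and the C5 hydroxyl to its pivalate. Both are released by one hydride reduction, placed last so that the catechol and the para-hydroxybenzyl alcohol never meet another reagent.

**13 to 12.** The ring B phenol is masked as its methyl ether. The O–CH3 bond is cut with a boron trihalide while C1 is still an ester, because a benzylic alcohol would be turned into a benzylic bromide by that reagent.

**12 to 11.** The C3–Br bond is disconnected. In 11 the C4 hydroxyl is free and the C5 oxygen is acylated, so C3 is the only open position ortho or para to a strong donor on ring A and is also meta to the ester. Ring B stays a bromo-anisole here, which is less reactive than a phenoxide.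

**11 to 10.** The C4 phenol comes from its silyl ether. This O–Si bond and the O–acyl bond at C5 are the handles that keep the two catechol oxygens distinct.

**10 to 7 and 8, through 9.** This is the key disconnection. The C6–C1 and C3–C2 bonds of ring A are cut, which takes 10 back to the bicyclo[2.2.2]octadiene 9 and then to the diene 7 and the alkyne 8. Cutting here makes all six ring A positions of 10 follow from one cycloaddition, with the arene formed without an oxidant by loss of the saturated two-carbon bridge of 9. The forward reaction must join the unsubstituted diene terminus to the β-carbon of 8 and the benzyl-bearing terminus to the ester-bearing carbon.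

**7 to 5, through 6.** The silyl dienol ether is opened at its O–Si bond to the cross-conjugated lithium dienolate 6, which comes from the enone 5 by removal of a proton from the CH2 next to the ketone. Forward, the enolisation must be kinetic, and the enolate must be trapped before the neighbouring acyl group can move.

**5 to 4.** The enol ester is cut at its O–acyl bond to give the diosphenol 4. A pivalate is chosen because it cannot be enolised, is slow to migrate and is a weak π-donor that will not contest the regiochemistry of the cycloaddition.

**4 to 1 and 2, through 3.** The C6–CH2 bond (the ring-to-benzyl bond) is cut to the bis-enolate 3 of the dione 1 and the benzylic bromide 2. This brings in ring B complete, with its bromine and with the linking carbon already at the CH2 oxidation level.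

## Alternatives that were turned down

Alternative 1: gold-catalysed furan–yne phenol synthesis.
- Disconnection: ring A is opened at C1–C6 and C4–C5 and its C5 oxygen is drawn from a furan. C1 and C6 are held in a 1,3-dihydroisobenzofuran whose two C–O bonds later become the CH2OH group and, after benzylic deoxygenation, the CH2 link.
- Forward key step: the furan–yne ether A1, treated with catalytic gold trichloride A2, would undergo alkyne activation, attack by the furan, ring opening and re-closure to the phenol A3. Ring A and the five-membered oxacycle form together.
- For: one catalytic operation near ambient temperature builds ring A with the C3 bromine already in place, and ring B enters as an aldehyde-derived fragment. On mildness and convergence of the ring-forming step it is stronger than the chosen route.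
- Against: A3 carries only the C5 oxygen. The C4 oxygen would have to be added later by ortho-oxidation of a bromophenol through an ortho-quinone, which is the kind of catechol chemistry this target tolerates worst. The oxacycle must then be opened reductively at the diarylmethyl C–O bond only. A1 is a secondary, benzylic propargylic ether that a Lewis acid such as A2 can ionise, and its bromofuran is a weakened nucleophile.
- Comparison: with fragment preparation, etherification, oxidation, reduction, reductive opening and desilylation it is no shorter. The chosen route sets both oxygens, already differentiated, in the ring-forming step and has the C6 CH2 at its final oxidation level from step 1.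

Alternative 2: three-component aryne coupling.
- Disconnection: the bonds from C1 and from C6 to their carbon substituents are both cut on an aryne spanning C1–C6, so ring A with its two oxygens is brought in as the silyl triflate A4.
- Forward key step: fluoride releases the aryne from A4. The isocyanide A5 adds at C1, the carbon remote from the methoxy group. The C6 aryl anion adds to the aldehyde A6, and the alkoxide closes onto the nitrilium carbon to give the iminolactone A7.
- For: the regiochemistry of addition to 3-alkoxyarynes is dependable, arguably more so than the frontier-orbital argument of the chosen cycloaddition. The step is convergent and runs at ambient temperature.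
- Against: A4 needs a multistep preparation from a differentially protected trioxygenated benzene. Both new carbons arrive at the wrong oxidation level: the C1 carbon as an imidate that must be hydrolysed and reduced, and the C6 carbon with a benzylic oxygen that must be removed without touching aryl bromides. The benzyl ether cannot be taken off by hydrogenolysis, the C3 bromination is still required, and the new stereocentre is wasted.
- Comparison: the count comes to roughly eleven or twelve operations against eight. The chosen route gives up some certainty in the bond-forming step and gains a skeleton that needs a single reduction.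

Alternative 3: ring A from a 3-alkoxyfuran and an ynoate.
- Disconnection: C5–C6 and C1–C2 are cut. The furan A8 supplies C2–C5 with the C3 bromine, the C4 methoxy group and the ring oxygen as the future C5 hydroxyl. The ynoate A9 supplies C1 and C6 with both carbon substituents.
- Forward key step: [4+2] cycloaddition of A8 and A9 gives the oxa-bridged adduct A10, which acid opens to the phenol A11.
- For: it is the shortest and most convergent plan. All six ring A positions, both bromines included, are fixed in one step, no electrophilic bromination is needed, and only ether cleavage and reduction remain. On step economy and on avoiding the bromination problem it is stronger than the chosen route.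
- Against: A8 is not a catalogue compound and 3-alkoxyfurans are labile. Furans are reluctant, reversible dienes, the bromine lowers the HOMO of A8, and A9 is a β-alkyl ynoate of low dienophilicity. The doubly activated propargylic–benzylic CH2 of A9 invites isomerisation to an allenoate on heating, and the opening of A10 must break the bridge C–O bond at C2 and not the one at C5.
- Comparison: the chosen route replaces the reversible furan addition by a cyclohexadiene addition made irreversible by loss of a two-carbon bridge, and it starts from catalogue materials. The price is three more steps and a late bromination.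

Key step: step 4

Remark: 2 and 8 are taken as catalogue reagents. Compound 9 is racemic, which is of no consequence because its two stereocentres vanish on aromatisation.

## Route

Step 1
Reactants: 1 cyclohexane-1,2-dione; 2 2-bromo-4-(bromomethyl)-1-methoxybenzene
Product: 4 3-[(3-bromo-4-methoxyphenyl)methyl]-2-hydroxycyclohex-2-en-1-one, via dilithium bis-enolate 3 (not isolated)
Conditions: LiN(iPr)2 (2.1 equiv), THF–DMPU, −78 to 0 °C; then 2 (0.95 equiv), −78 °C to rt; aq. HCl work-up
Reagents that add atoms: none
Why: Alkylation of a 1,2-dione dianion: two equivalents of amide base give the symmetric bis-enolate 3, whose terminal carbon is far more nucleophilic than its oxygens, so the benzylic bromide is taken up by C-alkylation. On acidic work-up the product settles as the more substituted, conjugated enol 4, and the aryl bromide and methyl ether are untouched.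

Step 2
Reactants: 4 3-[(3-bromo-4-methoxyphenyl)methyl]-2-hydroxycyclohex-2-en-1-one
Product: 5 2-[(3-bromo-4-methoxyphenyl)methyl]-6-oxocyclohex-1-en-1-yl 2,2-dimethylpropanoate
Conditions: t-BuCOCl, Et3N, DMAP (cat.), CH2Cl2, 0 °C to rt
Reagents that add atoms: pivaloyl chloride, CC(C)(C)C(=O)Cl
Why: O-Acylation of the acidic diosphenol hydroxyl under nucleophilic catalysis; the tetrasubstituted enol is the predominant tautomer of a 3-alkylcyclohexane-1,2-dione and is the one captured.

Step 3
Reactants: 5 2-[(3-bromo-4-methoxyphenyl)methyl]-6-oxocyclohex-1-en-1-yl 2,2-dimethylpropanoate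
Product: 7 2-[(3-bromo-4-methoxyphenyl)methyl]-6-[(tert-butyldimethylsilyl)oxy]cyclohexa-1,5-dien-1-yl 2,2-dimethylpropanoate, via lithium dienolate 6 (not isolated)
Conditions: LiN(iPr)2 (1.1 equiv), THF, −78 °C, 30 min; then t-BuMe2SiOTf, −78 °C; Et3N, pentane work-up
Reagents that add atoms: tert-butyldimethylsilyl trifluoromethanesulfonate, CC(C)(C)[Si](C)(C)OS(=O)(=O)C(F)(F)F
Why: Kinetic deprotonation of the enone at the CH2 next to the carbonyl gives the cross-conjugated dienolate 6, which is O-silylated (kinetic silyl dienol ether formation). The pivalate has no α-hydrogen, and trapping cold with the triflate rather than the slower chloride means 6 is never warmed, so its enolate oxygen has no time to take over the neighbouring acyl group. The aryl bromide tolerates the amide base at this temperature.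

Step 4
Reactants: 7 2-[(3-bromo-4-methoxyphenyl)methyl]-6-[(tert-butyldimethylsilyl)oxy]cyclohexa-1,5-dien-1-yl 2,2-dimethylpropanoate; 8 methyl prop-2-ynoate
Product: 10 methyl 2-[(3-bromo-4-methoxyphenyl)methyl]-4-[(tert-butyldimethylsilyl)oxy]-3-[(2,2-dimethylpropanoyl)oxy]benzoate, via bicyclo[2.2.2]octadiene adduct 9 (not isolated)
Conditions: 8 (4 equiv), 2,6-di-tert-butyl-4-methylphenol (cat.), o-xylene, sealed tube, 140 °C then 175 °C
Reagents that add atoms: none
Why: A thermal, concerted but asynchronous [4+2] cycloaddition of the electron-rich diene 7 to the electron-poor alkyne 8 forms the C6–C1 and C3–C2 bonds and gives the bicyclo[2.2.2]octa-2,5-diene 9. On further heating 9 undergoes a retro-[4+2] reaction that expels its saturated CH2–CH2 bridge as ethylene, the only bridge that can leave as a stable alkene, and the gain of aromaticity makes this irreversible; this is the Alder–Rickert reaction, known for 2-silyloxycyclohexa-1,3-dienes and acetylenic esters. Ring A is thus closed by an intermolecular suprafacial [4+2] addition and aromatised by cycloreversion, with no oxidant. The two bridgehead carbons of 9 form as a racemic pair whose relative configuration is fixed by the bicycle, and both become sp2 in 10, so no stereocentre remains. The selectivity needed is regiochemical: the silyl enol ether puts the largest HOMO coefficient on the unsubstituted terminus (future C3), which bonds to the β-carbon of 8 (future C2), so the ester ends para to the silyloxy group. The benzyl group on the other terminus (future C6) favours the same orientation, as a 1-alkyl diene gives the ortho adduct, and the enol pivalate, a much weaker donor, is the only substituent that points the other way. Because bonding at the unsubstituted terminus runs ahead, the crowded bond to the benzyl-bearing carbon forms late, which eases creation of the quaternary bridgehead, and the radical inhibitor together with the excess of 8 offsets polymerisation of the alkyne at these temperatures.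

Step 5
Reactants: 10 methyl 2-[(3-bromo-4-methoxyphenyl)methyl]-4-[(tert-butyldimethylsilyl)oxy]-3-[(2,2-dimethylpropanoyl)oxy]benzoate
Product: 11 methyl 2-[(3-bromo-4-methoxyphenyl)methyl]-3-[(2,2-dimethylpropanoyl)oxy]-4-hydroxybenzoate
Conditions: Bu4NF, AcOH (1:1), THF, 0 °C
Reagents that add atoms: none
Why: Fluoride cleavage of the aryl silyl ether; buffering with AcOH keeps the medium near neutral so that the neighbouring aryl pivalate neither hydrolyses nor shifts to the freed oxygen. Any acyl shift would in any case be biased toward 11, whose free hydroxyl is the one conjugated with the para ester.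

Step 6
Reactants: 11 methyl 2-[(3-bromo-4-methoxyphenyl)methyl]-3-[(2,2-dimethylpropanoyl)oxy]-4-hydroxybenzoate
Product: 12 methyl 5-bromo-2-[(3-bromo-4-methoxyphenyl)methyl]-3-[(2,2-dimethylpropanoyl)oxy]-4-hydroxybenzoate
Conditions: N-bromosuccinimide (1.0 equiv), i-Pr2NH (10 mol %), CH2Cl2, 0 °C, dark
Reagents that add atoms: N-bromosuccinimide, O=C1CCC(=O)N1Br
Why: Amine-catalysed ortho-bromination of a phenol: the acidic C4 hydroxyl (para ester, ortho acyloxy) reacts as its ammonium phenoxide, and the only free position ortho or para to it is C3, which is also meta to the ester. The ring B anisole, deactivated by its own bromine, and C2–H, meta to the hydroxyl, should not compete for one equivalent of reagent.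

Step 7
Reactants: 12 methyl 5-bromo-2-[(3-bromo-4-methoxyphenyl)methyl]-3-[(2,2-dimethylpropanoyl)oxy]-4-hydroxybenzoate
Product: 13 methyl 5-bromo-2-[(3-bromo-4-hydroxyphenyl)methyl]-3-[(2,2-dimethylpropanoyl)oxy]-4-hydroxybenzoate
Conditions: BBr3 (4 equiv), CH2Cl2, −78 to 0 °C; then ice–water
Reagents that add atoms: none
Why: Lewis acid cleavage of an aryl methyl ether (O-complexation, then SN2 attack of bromide on the methyl group). It precedes the reduction because a benzylic alcohol would be converted into a benzylic bromide by this reagent. Partial loss of the methyl ester or the pivalate here would be harmless, since step 8 also reduces a carboxylic acid and removes the pivalate anyway.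

Step 8
Reactants: 13 methyl 5-bromo-2-[(3-bromo-4-hydroxyphenyl)methyl]-3-[(2,2-dimethylpropanoyl)oxy]-4-hydroxybenzoate
Product: 14 6-bromo-3-[(3-bromo-4-hydroxyphenyl)methyl]-4-(hydroxymethyl)benzene-1,2-diol
Conditions: LiAlH4 (5 equiv), THF, 0 °C to rt, argon; then degassed aq. KNaC4H4O6 (potassium sodium tartrate), pH 5–6, 0 °C
Reagents that add atoms: none
Why: Hydride reduction: LiAlH4 first deprotonates the two phenols, then reduces the methyl ester to the primary alcohol and cleaves the aryl pivalate by acyl reduction, freeing the C5 hydroxyl; aryl bromides are not reduced at or below room temperature. The work-up under argon at pH 5–6 is meant to avoid catechol oxidation and quinone methide formation from the para-hydroxybenzyl alcohol.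

## Compound list

1 | cyclohexane-1,2-dione | O=C1CCCCC1=O | starting material
2 | 2-bromo-4-(bromomethyl)-1-methoxybenzene (3-bromo-4-methoxybenzyl bromide) | COc1ccc(CBr)cc1Br | starting material
3 | dilithium cyclohexa-1,3-diene-2,3-bis(olate) | [Li+].[Li+].[O-]C1=CCCC=C1[O-] | intermediate
4 | 3-[(3-bromo-4-methoxyphenyl)methyl]-2-hydroxycyclohex-2-en-1-one | O=C1CCCC(Cc2ccc(OC)c(Br)c2)=C1O | intermediate
5 | 2-[(3-bromo-4-methoxyphenyl)methyl]-6-oxocyclohex-1-en-1-yl 2,2-dimethylpropanoate | CC(C)(C)C(=O)OC1=C(Cc2ccc(OC)c(Br)c2)CCCC1=O | intermediate
6 | lithium 5-[(3-bromo-4-methoxyphenyl)methyl]-6-[(2,2-dimethylpropanoyl)oxy]cyclohexa-1,5-dien-1-olate | [Li+].[O-]C1=CCCC(Cc2ccc(OC)c(Br)c2)=C1OC(=O)C(C)(C)C | intermediate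
7 | 2-[(3-bromo-4-methoxyphenyl)methyl]-6-[(tert-butyldimethylsilyl)oxy]cyclohexa-1,5-dien-1-yl 2,2-dimethylpropanoate | CC(C)(C)C(=O)OC1=C(Cc2ccc(OC)c(Br)c2)CCC=C1O[Si](C)(C)C(C)(C)C | intermediate
8 | methyl prop-2-ynoate (methyl propiolate) | C#CC(=O)OC | starting material
9 | methyl 1-[(3-bromo-4-methoxyphenyl)methyl]-5-[(tert-butyldimethylsilyl)oxy]-6-[(2,2-dimethylpropanoyl)oxy]bicyclo[2.2.2]octa-2,5-diene-2-carboxylate (racemic) | COC(=O)C1=CC2CCC1(Cc1ccc(OC)c(Br)c1)C(OC(=O)C(C)(C)C)=C2O[Si](C)(C)C(C)(C)C | intermediate
10 | methyl 2-[(3-bromo-4-methoxyphenyl)methyl]-4-[(tert-butyldimethylsilyl)oxy]-3-[(2,2-dimethylpropanoyl)oxy]benzoate | COC(=O)c1ccc(O[Si](C)(C)C(C)(C)C)c(OC(=O)C(C)(C)C)c1Cc1ccc(OC)c(Br)c1 | intermediate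
11 | methyl 2-[(3-bromo-4-methoxyphenyl)methyl]-3-[(2,2-dimethylpropanoyl)oxy]-4-hydroxybenzoate | COC(=O)c1ccc(O)c(OC(=O)C(C)(C)C)c1Cc1ccc(OC)c(Br)c1 | intermediate
12 | methyl 5-bromo-2-[(3-bromo-4-methoxyphenyl)methyl]-3-[(2,2-dimethylpropanoyl)oxy]-4-hydroxybenzoate | COC(=O)c1cc(Br)c(O)c(OC(=O)C(C)(C)C)c1Cc1ccc(OC)c(Br)c1 | intermediate
13 | methyl 5-bromo-2-[(3-bromo-4-hydroxyphenyl)methyl]-3-[(2,2-dimethylpropanoyl)oxy]-4-hydroxybenzoate | COC(=O)c1cc(Br)c(O)c(OC(=O)C(C)(C)C)c1Cc1ccc(O)c(Br)c1 | intermediate
14 | 6-bromo-3-[(3-bromo-4-hydroxyphenyl)methyl]-4-(hydroxymethyl)benzene-1,2-diol | OCc1cc(Br)c(O)c(O)c1Cc1ccc(O)c(Br)c1 | target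

## Step count and least certain steps

Total step count: 8. Longest linear sequence: 8 steps (1 to 14).

**Step 4 (key step).** The cycloaddition at the tetrasubstituted diene may be slow. Thermal 1,5-hydrogen shifts could then move the diene out of position before it reacts, giving regioisomeric arenes, or the alkyne could polymerise. The pivaloyloxy group might also erode the regiocontrol. The fallback sets out from 7 and uses prop-2-ynal, a smaller and more electrophilic alkyne with the same polarisation, so that the cycloaddition can run at 60–80 °C, below the range of hydrogen shifts. This gives the bicyclo[2.2.2]octadiene carbaldehyde F1, which is heated to 150 °C to expel its two-carbon bridge and give 2-[(3-bromo-4-methoxyphenyl)methyl]-4-[(tert-butyldimethylsilyl)oxy]-3-[(2,2-dimethylpropanoyl)oxy]benzaldehyde F2. Chlorite oxidation (NaClO2, NaH2PO4, 2-methylbut-2-ene, aq. t-BuOH) gives the corresponding benzoic acid F3, and methylation with Me3SiCHN2 in MeOH–toluene comes back to the route at 10.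

**Step 1.** The strongly basic bis-enolate chemistry may suffer from O-alkylation, double alkylation or self-condensation of the dione. The fallback sets out from 1, which is silylated (t-BuMe2SiCl, imidazole, DMF) to 2-[(tert-butyldimethylsilyl)oxy]cyclohex-2-en-1-one F4. Its kinetic mono-enolate (LiN(iPr)2, THF, −78 °C) is alkylated with 2 to give 6-[(3-bromo-4-methoxyphenyl)methyl]-2-[(tert-butyldimethylsilyl)oxy]cyclohex-2-en-1-one F5 (racemic). Aqueous HCl in THF removes the silyl group, and the freed dione tautomerises to the more substituted enol, coming back at 4.

**Step 3.** In 6 the pivaloyl group may migrate from the enol oxygen to the neighbouring enolate oxygen before silylation. That would exchange the roles of the two oxygens and invert the regiochemistry of step 4. Deprotonation at the γ-position instead of next to the carbonyl is a second possibility. The fallback sets out from 5: LiN(iPr)2 is added to a mixture of 5 and Me3SiCl at −78 °C, so the enolate is silylated as it forms, giving 2-[(3-bromo-4-methoxyphenyl)methyl]-6-[(trimethylsilyl)oxy]cyclohexa-1,5-dien-1-yl 2,2-dimethylpropanoate F6. This is used crude with 8 under the conditions of step 4 and passes through the bicyclic adduct F7 to the aryl trimethylsilyl ether F8. Methanolysis of F8 on work-up comes back at 11 and makes step 5 unnecessary.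

**Step 6.** Chemoselectivity may be lost through electrophilic attack on ring B ortho to its methoxy group if the phenoxide pathway on ring A is not fast enough. The fallback sets out from 10 and merges desilylation and bromination: Bu4NF in THF at −78 °C generates the tetrabutylammonium phenoxide, which is trapped in the same flask by 2,4,4,6-tetrabromocyclohexa-2,5-dien-1-one. This donor transfers bromine to phenoxides but leaves aryl ethers alone. The sequence comes back at 12 and makes no new compound.

**Step 8.** After the phenols are deprotonated the ester is deactivated by the para oxygen and hindered by the ortho benzyl group. Forcing the reduction risks hydrogenolysis of the benzylic C–O bond through a quinone methide, or hydrodebromination. The fallback sets out from 13: LiOH in degassed aq. THF–MeOH cleaves both esters to 5-bromo-2-[(3-bromo-4-hydroxyphenyl)methyl]-3,4-dihydroxybenzoic acid F9. BH3·THF, an electrophilic reductant that does not touch aryl bromides and needs no strongly basic medium, then reduces the acid and comes back at 14.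

## Further compounds

F1 | step 4 | 1-[(3-bromo-4-methoxyphenyl)methyl]-5-[(tert-butyldimethylsilyl)oxy]-6-[(2,2-dimethylpropanoyl)oxy]bicyclo[2.2.2]octa-2,5-diene-2-carbaldehyde (racemic) | O=CC1=CC2CCC1(Cc1ccc(OC)c(Br)c1)C(OC(=O)C(C)(C)C)=C2O[Si](C)(C)C(C)(C)C
F2 | step 4 | 2-[(3-bromo-4-methoxyphenyl)methyl]-4-[(tert-butyldimethylsilyl)oxy]-3-[(2,2-dimethylpropanoyl)oxy]benzaldehyde | O=Cc1ccc(O[Si](C)(C)C(C)(C)C)c(OC(=O)C(C)(C)C)c1Cc1ccc(OC)c(Br)c1
F3 | step 4 | 2-[(3-bromo-4-methoxyphenyl)methyl]-4-[(tert-butyldimethylsilyl)oxy]-3-[(2,2-dimethylpropanoyl)oxy]benzoic acid | OC(=O)c1ccc(O[Si](C)(C)C(C)(C)C)c(OC(=O)C(C)(C)C)c1Cc1ccc(OC)c(Br)c1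
F4 | step 1 | 2-[(tert-butyldimethylsilyl)oxy]cyclohex-2-en-1-one | O=C1CCCC=C1O[Si](C)(C)C(C)(C)C
F5 | step 1 | 6-[(3-bromo-4-methoxyphenyl)methyl]-2-[(tert-butyldimethylsilyl)oxy]cyclohex-2-en-1-one (racemic) | O=C1C(Cc2ccc(OC)c(Br)c2)CCC=C1O[Si](C)(C)C(C)(C)C
F6 | step 3 | 2-[(3-bromo-4-methoxyphenyl)methyl]-6-[(trimethylsilyl)oxy]cyclohexa-1,5-dien-1-yl 2,2-dimethylpropanoate | CC(C)(C)C(=O)OC1=C(Cc2ccc(OC)c(Br)c2)CCC=C1O[Si](C)(C)C
F7 | step 3 | methyl 1-[(3-bromo-4-methoxyphenyl)methyl]-6-[(2,2-dimethylpropanoyl)oxy]-5-[(trimethylsilyl)oxy]bicyclo[2.2.2]octa-2,5-diene-2-carboxylate (racemic) | COC(=O)C1=CC2CCC1(Cc1ccc(OC)c(Br)c1)C(OC(=O)C(C)(C)C)=C2O[Si](C)(C)C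
F8 | step 3 | methyl 2-[(3-bromo-4-methoxyphenyl)methyl]-3-[(2,2-dimethylpropanoyl)oxy]-4-[(trimethylsilyl)oxy]benzoate | COC(=O)c1ccc(O[Si](C)(C)C)c(OC(=O)C(C)(C)C)c1Cc1ccc(OC)c(Br)c1
F0 | step 6 | none | none
F9 | step 8 | 5-bromo-2-[(3-bromo-4-hydroxyphenyl)methyl]-3,4-dihydroxybenzoic acid | OC(=O)c1cc(Br)c(O)c(O)c1Cc1ccc(O)c(Br)c1
A1 | alternative 1 | 4-bromo-2-[({1-[3-bromo-4-(triisopropylsilyloxy)phenyl]prop-2-yn-1-yl}oxy)methyl]furan (racemic) | C#CC(OCc1cc(Br)co1)c1ccc(O[Si](C(C)C)(C(C)C)C(C)C)c(Br)c1
A2 | alternative 1 | gold trichloride (AuCl3) | Cl[Au](Cl)Cl
A3 | alternative 1 | 5-bromo-1-[3-bromo-4-(triisopropylsilyloxy)phenyl]-1,3-dihydroisobenzofuran-7-ol (racemic) | Oc1cc(Br)cc2c1C(c1ccc(O[Si](C(C)C)(C(C)C)C(C)C)c(Br)c1)OC2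
A4 | alternative 2 | 3-(benzyloxy)-2-methoxy-6-(trimethylsilyl)phenyl trifluoromethanesulfonate | COc1c(OCc2ccccc2)ccc([Si](C)(C)C)c1OS(=O)(=O)C(F)(F)F
A5 | alternative 2 | tert-butyl isocyanide (2-isocyano-2-methylpropane) | CC(C)(C)[N+]#[C-]
A6 | alternative 2 | 3-bromo-4-methoxybenzaldehyde | COc1ccc(C=O)cc1Br
A7 | alternative 2 | 5-(benzyloxy)-3-(3-bromo-4-methoxyphenyl)-N-tert-butyl-4-methoxy-3H-isobenzofuran-1-imine (racemic) | CC(C)(C)N=C1OC(c2ccc(OC)c(Br)c2)c2c(OC)c(OCc3ccccc3)ccc12
A8 | alternative 3 | 3-bromo-4-methoxyfuran | COc1cocc1Br
A9 | alternative 3 | methyl 4-(3-bromo-4-methoxyphenyl)but-2-ynoate | COC(=O)C#CCc1ccc(OC)c(Br)c1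
A10 | alternative 3 | methyl 6-bromo-3-[(3-bromo-4-methoxyphenyl)methyl]-5-methoxy-7-oxabicyclo[2.2.1]hepta-2,5-diene-2-carboxylate (racemic) | COC(=O)C1=C(Cc2ccc(OC)c(Br)c2)C2OC1C(Br)=C2OC
A11 | alternative 3 | methyl 5-bromo-2-[(3-bromo-4-methoxyphenyl)methyl]-3-hydroxy-4-methoxybenzoate | COC(=O)c1cc(Br)c(OC)c(O)c1Cc1ccc(OC)c(Br)c1
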